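**Retrosynthetic overview**
1. The ten-membered carbocycle is closed last, through the C6–C7 bond; the lactone (O8–C12) and the cis-1,10-epoxide are already present in open-chain aldehyde 32.
2. Enabling feature: the homoallylic carbinol C6(OH)–C7H–C11(=C13H2) where the carbocycle meets the α-methylene lactone. It is the retron of γ-attack of a 3-(metallomethyl)butenolide (C13–C11=C7) on a C6 aldehyde, so Cr(II) on bromide 32 closes the ring, sets C7 and turns the butenolide C=C into the exo-methylene.
3. After ring closure only C6 (oxidation, then Felkin–Anh hydride) and C3 (desilylation, MnO2) are adjusted.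
4. 32 comes from three pieces: the butenolide by acylation/ring-closing metathesis at C8–OH (C8 from a Sharpless kinetic resolution); (Z)-C1=C10 by Negishi carboalumination, later epoxidised with the ent-Shi ketone; C3–C4 by Ni/Cr coupling with 2-iodoallyl angelate 9 (C5 from D-glyceraldehyde acetonide).
5. Ring order: epoxide (step 14) → butenolide (step 17) → ten-membered ring (step 20).

Key step: step 20

Remark: locants C1–C15 are the germacrane locants the atoms carry in the target (lactone on O8, C13 and C15 exocyclic methylenes); the C3 carbinol is carried as both epimers from step 12 to step 23 because C3 ends as the ketone, so the SMILES of 24–37 leave C3 undefined.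

**Step 1**
Reactants: 1 (R)-2,2-dimethyl-1,3-dioxolane-4-carbaldehyde
Product: 2 (S)-4-ethynyl-2,2-dimethyl-1,3-dioxolane
Conditions: dimethyl (1-diazo-2-oxopropyl)phosphonate, K2CO3, MeOH, 0 °C → rt
Reagents that add atoms: dimethyl (1-diazo-2-oxopropyl)phosphonate, CC(=O)C(=[N+]=[N-])P(=O)(OC)OC
Why: Ohira–Bestmann (Seyferth–Gilbert) homologation turns the aldehyde into the terminal alkyne without touching the adjacent stereocentre, which becomes C5.

**Step 2**
Reactants: 2 (S)-4-ethynyl-2,2-dimethyl-1,3-dioxolane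
Product: 3 (S)-but-3-yne-1,2-diol
Conditions: AcOH–H2O (4:1), 40 °C
Reagents that add atoms: none
Why: Acid-catalysed acetal hydrolysis frees the diol and leaves the stereocentre untouched.

**Step 3**
Reactants: 3 (S)-but-3-yne-1,2-diol
Product: 4 (S)-1-(triethylsilyloxy)but-3-yn-2-ol
Conditions: Et3SiCl (1.05 equiv), imidazole, CH2Cl2, −40 °C
Reagents that add atoms: chlorotriethylsilane, CC[Si](Cl)(CC)CC
Why: Silylation at low temperature should select the primary hydroxyl (the future C6–O) over the propargylic secondary one.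

**Step 4**
Reactants: 4 (S)-1-(triethylsilyloxy)but-3-yn-2-ol; 5 angelic acid
Product: 7 (S)-1-(triethylsilyloxy)but-3-yn-2-yl angelate, via mixed anhydride 6 (not isolated)
Conditions: 5, 2,4,6-trichlorobenzoyl chloride, Et3N, toluene, rt; then 4, 80 °C (no DMAP)
Reagents that add atoms: none
Why: Yamaguchi esterification through the mixed anhydride, run without a nucleophilic catalyst, should acylate the secondary alcohol without Z→E isomerisation of the angelate.

**Step 5**
Reactants: 7 (S)-1-(triethylsilyloxy)but-3-yn-2-yl angelate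
Product: 9 (R)-3-iodo-1-(triethylsilyloxy)but-3-en-2-yl angelate, via alkenylborane 8 (not isolated)
Conditions: B-iodo-9-BBN, hexane–CH2Cl2, −20 °C; then AcOH, 0 °C
Reagents that add atoms: B-iodo-9-borabicyclo[3.3.1]nonane, IB1C2CCCC1CCC2
Why: Markovnikov syn-haloboration of the terminal alkyne followed by protodeboronation gives the 2-iodo-1-alkene (formal hydroiodination) that will become C4=C15.

**Step 6**
Reactants: 10 acrolein; 11 propargyl bromide
Product: 13 rac-hex-1-en-5-yn-3-ol, via allenylzinc bromide 12 (not isolated)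
Conditions: Zn dust, THF–sat. aq. NH4Cl, 0 °C
Reagents that add atoms: none
Why: Barbier propargylation (SE2′ addition of the allenylzinc species, 1,2 to the enal) gives the homopropargylic vinyl carbinol.

**Step 7**
Reactants: 13 rac-hex-1-en-5-yn-3-ol
Product: 14 (R)-hex-1-en-5-yn-3-ol
Conditions: Ti(OiPr)4 (15 mol %), L-(+)-DIPT (20 mol %), t-BuOOH (0.6 equiv), 4 Å MS, CH2Cl2, −20 °C
Reagents that add atoms: none
Why: Sharpless kinetic resolution: with L-(+)-tartrate the S enantiomer of a vinyl carbinol is epoxidised faster, so the R alcohol (future C8) should be recovered.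

**Step 8**
Reactants: 14 (R)-hex-1-en-5-yn-3-ol
Product: 17 (3R,5Z)-6-iodo-5-methylhexa-1,5-dien-3-ol, via (E)-alkenylalane 15 (not isolated), via (Z)-oxaaluminacycle 16 (not isolated)
Conditions: Me3Al (3 equiv), Cp2ZrCl2 (25 mol %), (CH2Cl)2, rt, then 60 °C; then I2, THF, −30 °C
Reagents that add atoms: trimethylaluminium, C[Al](C)C; iodine, II
Why: Negishi Zr-catalysed carboalumination followed by alkoxide-chelation-driven isomerisation (net anti-carbometalation of a homopropargylic alcohol) and iodinolysis with retention should give the (Z)-iodoalkene needed for the cis-epoxide.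

**Step 9**
Reactants: 17 (3R,5Z)-6-iodo-5-methylhexa-1,5-dien-3-ol
Product: 18 (3R,5Z)-6-iodo-3-(4-methoxybenzyloxy)-5-methylhexa-1,5-diene
Conditions: NaH, 4-methoxybenzyl chloride, Bu4NI (cat.), DMF, 0 °C
Reagents that add atoms: 4-methoxybenzyl chloride, COc1ccc(CCl)cc1
Why: Williamson etherification masks C8–OH with a group that is later removed oxidatively.

**Step 10**
Reactants: 18 (3R,5Z)-6-iodo-3-(4-methoxybenzyloxy)-5-methylhexa-1,5-diene; 19 oxirane
Product: 21 (3Z,6R)-6-(4-methoxybenzyloxy)-4-methylocta-3,7-dien-1-ol, via alkenyllithium 20 (not isolated)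
Conditions: t-BuLi (2.1 equiv), Et2O, −78 °C; then oxirane, −78 → 0 °C
Reagents that add atoms: none
Why: Iodine–lithium exchange proceeds with retention of the Z geometry and the alkenyllithium opens oxirane, adding C2 and C3.

**Step 11**
Reactants: 21 (3Z,6R)-6-(4-methoxybenzyloxy)-4-methylocta-3,7-dien-1-ol
Product: 22 (3Z,6R)-6-(4-methoxybenzyloxy)-4-methylocta-3,7-dienal
Conditions: TEMPO (10 mol %), PhI(OAc)2, CH2Cl2, rt; used crude
Reagents that add atoms: none
Why: Oxoammonium (TEMPO) oxidation is base-free, so the β,γ-unsaturated aldehyde should not move into conjugation.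

**Step 12**
Reactants: 22 (3Z,6R)-6-(4-methoxybenzyloxy)-4-methylocta-3,7-dienal; 9 (R)-3-iodo-1-(triethylsilyloxy)but-3-en-2-yl angelate
Product: 24 C3 carbinol (C3 epimers), via alkenylchromium 23 (not isolated)
Conditions: CrCl2 (4 equiv), NiCl2 (2 mol %), DMSO, rt
Reagents that add atoms: none
Why: Nozaki–Hiyama–Kishi alkenylation joins C3 to C4 in the presence of the ester and ethers; C3 forms as both epimers, which is harmless because it ends as the ketone.

**Step 13**
Reactants: 24 C3 carbinol
Product: 25 3-O-TBS ether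
Conditions: TBSOTf, 2,6-lutidine, CH2Cl2, −78 °C
Reagents that add atoms: tert-butyldimethylsilyl triflate, CC(C)(C)[Si](C)(C)OS(=O)(=O)C(F)(F)F
Why: Silylation keeps C3 at the alcohol level, so that later the C6 aldehyde is the only reactive carbonyl.

**Step 14**
Reactants: 25 3-O-TBS ether
Product: 26 (1S,10R)-cis-epoxide
Conditions: ent-Shi ketone (L-fructose-derived, 30 mol %), Oxone, K2CO3, Bu4NHSO4, MeCN–(MeO)2CH2–aq. buffer (pH 10.5), 0 °C
Reagents that add atoms: potassium peroxymonosulfate (Oxone), [K+].[O-]S(=O)(=O)OO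
Why: Shi epoxidation attacks the only electron-rich trisubstituted alkene stereospecifically (Z → cis); the spiro transition state with the C1–H in the hindered quadrant predicts the 1S,10R epoxide for the enantiomeric ketone.

**Step 15**
Reactants: 26 (1S,10R)-cis-epoxide
Product: 27 C8 alcohol
Conditions: DDQ, CH2Cl2–pH 7 buffer, 0 °C
Reagents that add atoms: none
Why: Oxidative cleavage of the 4-methoxybenzyl ether is neutral and spares the epoxide, the silyl ethers and the angelate.

**Step 16**
Reactants: 27 C8 alcohol; 28 2-(bromomethyl)acrylic acid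
Product: 29 C8 2-(bromomethyl)acrylate
Conditions: DIC, DMAP (10 mol %), CH2Cl2, 0 °C
Reagents that add atoms: none
Why: Steglich-type carbodiimide esterification acylates the only free hydroxyl with the acid that supplies C11, C12 and C13.

**Step 17**
Reactants: 29 C8 2-(bromomethyl)acrylate
Product: 30 3-(bromomethyl)butenolide
Conditions: Hoveyda–Grubbs II (10 mol %), toluene (5 mM), 60 °C
Reagents that add atoms: none
Why: Ring-closing metathesis between the C7 vinyl group and the acrylate closes the butenolide with loss of ethene; the phosphine-free catalyst avoids alkylation by the allylic bromide, and the hindered C4=C15 and electron-poor angelate alkenes should not compete.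

**Step 18**
Reactants: 30 3-(bromomethyl)butenolide
Product: 31 C6 primary alcohol
Conditions: AcOH–THF–H2O (3:1:1), rt
Reagents that add atoms: none
Why: Mild acid hydrolysis removes the primary triethylsilyl ether while the secondary TBS ether, the epoxide, the allylic bromide and the esters should survive.

**Step 19**
Reactants: 31 C6 primary alcohol
Product: 32 C6 aldehyde (seco-aldehyde)
Conditions: TEMPO (10 mol %), PhI(OAc)2, CH2Cl2, rt; used at once
Reagents that add atoms: none
Why: Base-free oxoammonium oxidation gives the α-acyloxy β,γ-unsaturated aldehyde without epimerising C5 or moving the C4=C15 bond.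

**Step 20**
Reactants: 32 C6 aldehyde (seco-aldehyde)
Product: 34 (3RS,6R)-3-O-TBS-6-hydroxy macrocycle, via allylchromium 33 (not isolated)
Conditions: CrCl2 (10 equiv), THF, rt, syringe-pump addition of 32 over 12 h (final 1 mM); AcOH–H2O quench, 0 °C
Reagents that add atoms: none
Why: Cr(II) reduces the allylic bromide by two single-electron transfers to the σ-allylchromium(III) species 33, which adds to the C6 aldehyde through its γ-carbon C7 (SE2′) in a six-membered chair transition state, so the butenolide C7=C11 bond becomes the C11=C13 exo-methylene. The closest known reaction type is the Nozaki–Hiyama allylation, known intermolecularly for 3-(bromomethyl)furan-2(5H)-one and intramolecularly for allyl halide/aldehyde closures of ten-membered carbocycles. The ten-membered ring closes by intramolecular carbonyl allylation (10-exo-trig at the aldehyde), helped by high dilution and by two turn elements in the chain, the cis-epoxide and the sp2 centre C4. C7 is controlled by the C8 stereocentre of the butenolide: C6 should arrive anti to C9 (torsion C6–C7–C8–C9 near 150° in the trans mode, against a nearly eclipsed 30° in the cis mode), giving the trans-fused lactone. At C6 the chair with the aldehyde residue equatorial and Felkin–Anh control by the C5 acyloxy group both point to the 6R carbinol, which is accepted because C6 is re-set in steps 21 and 22 and either epimer serves. The step needs chemoselection for the aldehyde, secured by keeping C3 as a silyl ether so that the aldehyde is the only reactive carbonyl and the C5 angelate is an unactivated allylic ester, and γ-regioselection, which is inherent to allylchromium reagents.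

**Step 21**
Reactants: 34 (3RS,6R)-3-O-TBS-6-hydroxy macrocycle
Product: 35 6-ketone
Conditions: Dess–Martin periodinane, CH2Cl2, 0 °C → rt
Reagents that add atoms: none
Why: Dess–Martin oxidation of the only free alcohol erases the C6 configuration under non-basic conditions that should spare the epimerisable C5 and C7 centres.

**Step 22**
Reactants: 35 6-ketone
Product: 36 (6S)-alcohol
Conditions: NaBH4, CeCl3·7H2O, MeOH, −78 °C
Reagents that add atoms: none
Why: Luche reduction delivers hydride 1,2 to the only ketone (CeCl3 suppresses conjugate reduction of the methylene lactone); Felkin–Anh attack anti to the C5–O(angelate) bond, on the ring face opposite the C7–C11 bond, should give the 6S carbinol syn to the angelate.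

**Step 23**
Reactants: 36 (6S)-alcohol
Product: 37 3,6-diol
Conditions: TBAF, AcOH (1:1), THF, rt
Reagents that add atoms: none
Why: Buffered fluoride desilylation frees C3–OH without acyl migration from O5 to O6 and without opening the epoxide.

**Step 24**
Reactants: 37 3,6-diol
Product: 38 CNP0348992.1
Conditions: activated MnO2, CH2Cl2, rt
Reagents that add atoms: none
Why: MnO2 oxidises only the allylic C3 carbinol (both epimers) to the cross-conjugated enone and leaves the non-allylic C6 alcohol untouched.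

**Compound list**
1 | (R)-2,2-dimethyl-1,3-dioxolane-4-carbaldehyde (D-glyceraldehyde acetonide) | O=C[C@H]1COC(C)(C)O1 | starting material
2 | (S)-4-ethynyl-2,2-dimethyl-1,3-dioxolane | C#C[C@H]1COC(C)(C)O1 | intermediate
3 | (S)-but-3-yne-1,2-diol | C#C[C@H](O)CO | intermediate
4 | (S)-1-(triethylsilyloxy)but-3-yn-2-ol | C#C[C@H](O)CO[Si](CC)(CC)CC | intermediate
5 | angelic acid, (Z)-2-methylbut-2-enoic acid | C/C=C(/C)C(=O)O | starting material
6 | angelic 2,4,6-trichlorobenzoic anhydride | C/C=C(/C)C(=O)OC(=O)c1c(Cl)cc(Cl)cc1Cl | intermediate (not isolated)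
7 | (S)-1-(triethylsilyloxy)but-3-yn-2-yl angelate | C#C[C@H](OC(=O)/C(C)=C\C)CO[Si](CC)(CC)CC | intermediate
8 | (Z)-2-iodoalkenyl-9-BBN from 7 (B and I cis) | I/C(=C\B1C2CCCC1CCC2)[C@H](OC(=O)/C(C)=C\C)CO[Si](CC)(CC)CC | intermediate (not isolated)
9 | (R)-3-iodo-1-(triethylsilyloxy)but-3-en-2-yl angelate | C=C(I)[C@H](OC(=O)/C(C)=C\C)CO[Si](CC)(CC)CC | intermediate
10 | acrolein | C=CC=O | starting material
11 | propargyl bromide | C#CCBr | starting material
12 | allenylzinc bromide | C=C=C[Zn]Br | intermediate (not isolated)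
13 | rac-hex-1-en-5-yn-3-ol | C=CC(O)CC#C | intermediate
14 | (R)-hex-1-en-5-yn-3-ol | C=C[C@@H](CC#C)O | intermediate
15 | (E)-alkenyldimethylalane, O-dimethylaluminium alkoxide of 14 | C=C[C@@H](C/C(C)=C/[Al](C)C)O[Al](C)C | intermediate (not isolated)
16 | (Z)-configured six-membered oxaaluminacycle (Al on C1 chelated by O8) | C=C[C@H]1C/C(C)=C\[Al](C)O1 | intermediate (not isolated)
17 | (3R,5Z)-6-iodo-5-methylhexa-1,5-dien-3-ol | C=C[C@@H](C/C(C)=C\I)O | intermediate
18 | (3R,5Z)-6-iodo-3-(4-methoxybenzyloxy)-5-methylhexa-1,5-diene | C=C[C@@H](C/C(C)=C\I)OCc1ccc(OC)cc1 | intermediate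
19 | oxirane | C1CO1 | starting material
20 | (Z)-alkenyllithium from 18 | C=C[C@@H](C/C(C)=C\[Li])OCc1ccc(OC)cc1 | intermediate (not isolated)
21 | (3Z,6R)-6-(4-methoxybenzyloxy)-4-methylocta-3,7-dien-1-ol | C=C[C@@H](C/C(C)=C\CCO)OCc1ccc(OC)cc1 | intermediate
22 | (3Z,6R)-6-(4-methoxybenzyloxy)-4-methylocta-3,7-dienal | C=C[C@@H](C/C(C)=C\CC=O)OCc1ccc(OC)cc1 | intermediate
23 | alkenylchromium(III) dichloride from 9 | C=C([Cr](Cl)Cl)[C@H](OC(=O)/C(C)=C\C)CO[Si](CC)(CC)CC | intermediate (not isolated)
24 | C3 carbinol: open chain C6→C8 with vinyl on C8; 3-OH (3RS), 5-O-angeloyl (5S), 6-O-TES, 8-O-PMB (8R), (Z)-C1=C10, C4=C15H2 | C=C[C@@H](C/C(C)=C\CC(O)C(=C)[C@H](OC(=O)/C(C)=C\C)CO[Si](CC)(CC)CC)OCc1ccc(OC)cc1 | intermediate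
25 | 3-O-TBS ether of 24 | C=C[C@@H](C/C(C)=C\CC(O[Si](C)(C)C(C)(C)C)C(=C)[C@H](OC(=O)/C(C)=C\C)CO[Si](CC)(CC)CC)OCc1ccc(OC)cc1 | intermediate
26 | (1S,10R)-cis-1,10-epoxide of 25 | C=C[C@@H](C[C@@]1(C)O[C@H]1CC(O[Si](C)(C)C(C)(C)C)C(=C)[C@H](OC(=O)/C(C)=C\C)CO[Si](CC)(CC)CC)OCc1ccc(OC)cc1 | intermediate
27 | C8 alcohol (26 without the PMB group) | C=C[C@@H](C[C@@]1(C)O[C@H]1CC(O[Si](C)(C)C(C)(C)C)C(=C)[C@H](OC(=O)/C(C)=C\C)CO[Si](CC)(CC)CC)O | intermediate
28 | 2-(bromomethyl)acrylic acid | C=C(CBr)C(=O)O | starting material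
29 | 8-O-[2-(bromomethyl)acryloyl] ester of 27 | C=C[C@@H](C[C@@]1(C)O[C@H]1CC(O[Si](C)(C)C(C)(C)C)C(=C)[C@H](OC(=O)/C(C)=C\C)CO[Si](CC)(CC)CC)OC(=O)C(=C)CBr | intermediate
30 | 3-(bromomethyl)butenolide (ring O8–C12–C11=C7–C8), chain with 6-O-TES | BrCC1=C[C@@H](C[C@@]2(C)O[C@H]2CC(O[Si](C)(C)C(C)(C)C)C(=C)[C@H](OC(=O)/C(C)=C\C)CO[Si](CC)(CC)CC)OC1=O | intermediate
31 | C6 primary alcohol of 30 | BrCC1=C[C@@H](C[C@@]2(C)O[C@H]2CC(O[Si](C)(C)C(C)(C)C)C(=C)[C@H](OC(=O)/C(C)=C\C)CO)OC1=O | intermediate
32 | C6 aldehyde (seco-aldehyde; 1S,5S,8R,10R) | BrCC1=C[C@@H](C[C@@]2(C)O[C@H]2CC(O[Si](C)(C)C(C)(C)C)C(=C)[C@H](OC(=O)/C(C)=C\C)C=O)OC1=O | intermediate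
33 | allylchromium(III) dichloride from 32 | Cl[Cr](Cl)CC1=C[C@@H](C[C@@]2(C)O[C@H]2CC(O[Si](C)(C)C(C)(C)C)C(=C)[C@H](OC(=O)/C(C)=C\C)C=O)OC1=O | intermediate (not isolated)
34 | (1S,3RS,5S,6R,7R,8R,10R)-5-angeloyloxy-3-(tert-butyldimethylsilyloxy)-1,10-epoxy-6-hydroxygermacra-4(15),11(13)-dien-12,8-olide (6R expected; the 6S epimer would be carried on equally) | C=C1C(=O)O[C@@H]2C[C@@]3(C)O[C@H]3CC(O[Si](C)(C)C(C)(C)C)C(=C)[C@H](OC(=O)/C(C)=C\C)[C@H](O)[C@@H]12 | intermediate
35 | 6-oxo analogue of 34 (1S,3RS,5S,7S,8R,10R) | C=C1C(=O)O[C@@H]2C[C@@]3(C)O[C@H]3CC(O[Si](C)(C)C(C)(C)C)C(=C)[C@H](OC(=O)/C(C)=C\C)C(=O)[C@@H]12 | intermediate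
36 | (6S)-alcohol, 3-O-TBS (1S,3RS,5S,6S,7R,8R,10R) | C=C1C(=O)O[C@@H]2C[C@@]3(C)O[C@H]3CC(O[Si](C)(C)C(C)(C)C)C(=C)[C@H](OC(=O)/C(C)=C\C)[C@@H](O)[C@@H]12 | intermediate
37 | 3,6-diol (1S,3RS,5S,6S,7R,8R,10R) | C=C1C(=O)O[C@@H]2C[C@@]3(C)O[C@H]3CC(O)C(=C)[C@H](OC(=O)/C(C)=C\C)[C@@H](O)[C@@H]12 | intermediate
38 | CNP0348992.1, (1S,5S,6S,7R,8R,10R)-5-angeloyloxy-1,10-epoxy-6-hydroxy-3-oxogermacra-4(15),11(13)-dien-12,8-olide | C=C1C(=O)O[C@@H]2C[C@@]3(C)O[C@H]3CC(=O)C(=C)[C@H](OC(=O)/C(C)=C\C)[C@@H](O)[C@@H]12 | target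

**Step count**
Total: 24 steps. Longest linear sequence: 19 steps (steps 6–24); the five-step branch (steps 1–5) joins at step 12.

**Steps most likely to fail**

Step 20 (ring closure). Intermolecular allylation may outrun the ten-membered closure and give dimers and oligomers; closure may occur on the other butenolide face (cis fusion); the new C6 chromium alkoxide may migrate onto the lactone carbonyl (translactonisation). The fallback moves the ring closure to the C3–C4 bond; it sets out from 21 (and 9) and returns at 37. Alcohol 21 would be silylated (TBSCl, imidazole) to silyl ether F1, epoxidised as in step 14 to epoxide F2, freed from the PMB group (DDQ) to allylic alcohol F3, esterified with 28 to acrylate F4 and closed by metathesis to bromomethyl butenolide F5. Iodide 9 would be desilylated (AcOH–THF–H2O) to iodo alcohol F6 and oxidised (TEMPO, PhI(OAc)2) to iodo aldehyde F7. CrCl2 without nickel would join F5 and F7 intermolecularly (the allylic bromide reacts, the alkenyl iodide does not) to lactone carbinol F8. Dess–Martin oxidation to ketone F9 and Luche reduction would give 6S alcohol F10. HF·pyridine would remove the primary silyl group to give diol F11, and TEMPO/PhI(OAc)2 would oxidise only the primary alcohol to hydroxy aldehyde F12. Ni/Cr-mediated intramolecular alkenylation of F12 at high dilution would close the ring at C3–C4 and give 37 directly.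

Step 22 (C6 reduction). Hydride may be delivered to the wrong face of the C6 ketone if the ring conformation overrides Felkin–Anh control, or the ketone may enolise toward C5 or C7 before it is reduced. The fallback replaces the redox pair by an inversion; it sets out from 34 and returns at 36. If 34 is the 6R epimer as predicted, Mitsunobu reaction with 4-nitrobenzoic acid (PPh3, DIAD) would give the inverted 6S ester, 4-nitrobenzoate F13. Mild methanolysis of this activated ester (K2CO3, MeOH, −20 °C; the hindered conjugated angelate reacts more slowly) would give 36, and steps 21 and 22 would be omitted.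

Step 12 (fragment coupling). The allylic angelate may be lost by β-elimination from the alkenyl-nickel/chromium intermediate (allene formation), or slow coupling may let the β,γ-unsaturated aldehyde slip into conjugation. The fallback introduces the ester after the coupling; it sets out from 2 (and 22) and returns at 25. Alkyne 2 would be converted by α-selective nickel-catalysed hydroalumination (DIBAL-H, Ni(dppp)Cl2) and iodination into iodoalkene acetonide F14, which carries no acyloxy leaving group. Ni/Cr coupling with 22 would give allylic alcohol F15, silylation (TBSOTf) silyl ether F16, acetal hydrolysis (aq. AcOH) diol F17, and selective primary silylation (Et3SiCl) hydroxy silyl ether F18. DMAP-free Yamaguchi esterification with 5 would then give 25.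

**Further compounds**
F1 | step 20 | 1-O-TBS ether of 21 | C=C[C@@H](C/C(C)=C\CCO[Si](C)(C)C(C)(C)C)OCc1ccc(OC)cc1
F2 | step 20 | cis-epoxide of F1 | C=C[C@@H](C[C@@]1(C)O[C@H]1CCO[Si](C)(C)C(C)(C)C)OCc1ccc(OC)cc1
F3 | step 20 | allylic alcohol from F2 (PMB removed) | C=C[C@@H](C[C@@]1(C)O[C@H]1CCO[Si](C)(C)C(C)(C)C)O
F4 | step 20 | 2-(bromomethyl)acrylate of F3 | C=C[C@@H](C[C@@]1(C)O[C@H]1CCO[Si](C)(C)C(C)(C)C)OC(=O)C(=C)CBr
F5 | step 20 | 3-(bromomethyl)butenolide with epoxy side chain ending in CH2OTBS | BrCC1=C[C@@H](C[C@@]2(C)O[C@H]2CCO[Si](C)(C)C(C)(C)C)OC1=O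
F6 | step 20 | (R)-1-hydroxy-3-iodobut-3-en-2-yl angelate | C=C(I)[C@H](OC(=O)/C(C)=C\C)CO
F7 | step 20 | (R)-3-iodo-1-oxobut-3-en-2-yl angelate | C=C(I)[C@H](OC(=O)/C(C)=C\C)C=O
F8 | step 20 | intermolecular allylation product, trans α-methylene lactone with (6R)-carbinol | C=C1C(=O)O[C@H](C[C@@]2(C)O[C@H]2CCO[Si](C)(C)C(C)(C)C)[C@H]1[C@@H](O)[C@@H](OC(=O)/C(C)=C\C)C(I)=C
F9 | step 20 | 6-ketone of F8 | C=C1C(=O)O[C@H](C[C@@]2(C)O[C@H]2CCO[Si](C)(C)C(C)(C)C)[C@H]1C(=O)[C@@H](OC(=O)/C(C)=C\C)C(I)=C
F10 | step 20 | (6S)-alcohol from F9 | C=C1C(=O)O[C@H](C[C@@]2(C)O[C@H]2CCO[Si](C)(C)C(C)(C)C)[C@H]1[C@H](O)[C@@H](OC(=O)/C(C)=C\C)C(I)=C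
F11 | step 20 | diol from F10 (primary TBS removed) | C=C1C(=O)O[C@H](C[C@@]2(C)O[C@H]2CCO)[C@H]1[C@H](O)[C@@H](OC(=O)/C(C)=C\C)C(I)=C
F12 | step 20 | C3 hydroxy aldehyde with C4 alkenyl iodide | C=C1C(=O)O[C@H](C[C@@]2(C)O[C@H]2CC=O)[C@H]1[C@H](O)[C@@H](OC(=O)/C(C)=C\C)C(I)=C
F13 | step 22 | (6S)-4-nitrobenzoate of the macrocycle, 3-O-TBS | C=C1C(=O)O[C@@H]2C[C@@]3(C)O[C@H]3CC(O[Si](C)(C)C(C)(C)C)C(=C)[C@H](OC(=O)/C(C)=C\C)[C@@H](OC(=O)c4ccc(cc4)[N+](=O)[O-])[C@@H]12
F14 | step 12 | (R)-4-(1-iodoethenyl)-2,2-dimethyl-1,3-dioxolane | C=C(I)[C@H]1COC(C)(C)O1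
F15 | step 12 | C3 carbinol with 5,6-O-isopropylidene (C3 epimers) | C=C[C@@H](C/C(C)=C\CC(O)C(=C)[C@H]1COC(C)(C)O1)OCc1ccc(OC)cc1
F16 | step 12 | 3-O-TBS ether of F15 | C=C[C@@H](C/C(C)=C\CC(O[Si](C)(C)C(C)(C)C)C(=C)[C@H]1COC(C)(C)O1)OCc1ccc(OC)cc1
F17 | step 12 | 5,6-diol from F16 | C=C[C@@H](C/C(C)=C\CC(O[Si](C)(C)C(C)(C)C)C(=C)[C@H](O)CO)OCc1ccc(OC)cc1
F18 | step 12 | 6-O-TES ether of F17 (5-OH free) | C=C[C@@H](C/C(C)=C\CC(O[Si](C)(C)C(C)(C)C)C(=C)[C@H](O)CO[Si](CC)(CC)CC)OCc1ccc(OC)cc1
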